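The constants used here were set for the occasion; the rest is arithmetic.

This flask is slow. In beta the electrophile's half-life by the step that makes target, with the charges as they stand, is 0.97 min, and the run lasts 1.5 min, of which 50 s goes on dosing.

the same everywhere: electrophile 5.0 × 10⁻⁴ M (fed, over 50 s); time 1.5 min
- beta: nucleophile 1.50 equiv; the fed solution adds 0.20 times the starting volume
- gamma: nucleophile 3.00 equiv; the fed solution adds 0.20 times the starting volume
- theta: nucleophile 6.00 equiv; the fed solution adds 0.20 times the starting volume

    electrophile + nucleophile → acid set free + target (k1 = 15.8 M⁻¹ s⁻¹)
    nucleophile + acid set free ⇌ protonated nucleophile, settled at all times (K2 = 2.9 × 10⁵ M⁻¹)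
    acid set free + target → side product (k3 = 93.5 M⁻¹ s⁻¹)
    2 nucleophile → homo dimer (k4 = 5.68 M⁻¹ s⁻¹)

- where a step has two of a species, its rate is k times that concentration squared, and two are used at each turn
- charges are per starting volume, the dose included; the dosed solution carries all of it
- run time (beta): 1.5 min

1. part of the electrophile that has reacted at the end, beta
2. part of the electrophile that has reacted at the end, gamma
3. part of the electrophile that has reacted at the end, theta
4. what raising the equivalents of nucleophile from its lowest to its highest value here does to the part of the electrophile that has reacted (changes below 5 percentage points count as none) (no change / it rises / it falls)

Here is what you take over. The acid set free goes onto nucleophile, because the equilibrium constant times the starting nucleophile is 220. So each turn uses one nucleophile and binds a second as protonated nucleophile. Nucleophile also leaves as homo dimer.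

Watch one number. Divide the rate at which the target step uses nucleophile by the rate at which dimerisation uses it. Time and volume drop out. What stays is electrophile over nucleophile, times the split factor, the target step's constant over twice the dimer step's constant, 1.39.

Put in the whole charges and this ratio is 0.927 for beta and 0.232 for theta. So don't count extra nucleophile as extra target. I expect the part reacted to rise with the equivalents, but by less than their factor of 4.00.

For beta I commit to a figure. The average electrophile arrives at the middle of the dose, so it stays 65.0 s. I treat its decay as pseudo-first-order, with nucleophile guessed at 0.5 of its charge, and get 32.0% reacted.

The forecast gives 30% for beta, below my figure, 44% for gamma and 56% for theta, and on raising the equivalents it answers it rises, holding that “conversion rises with equivalents but less than proportionally”.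

The simulation gives 28.9% for beta, below my 32.0%, then 42.7% for gamma and 55.6% for theta; from beta to theta the part reacted goes as follows: it rises, by 27 percentage points. With the dimer step struck out, gamma reaches 61.3%. At the end beta keeps 71% of its electrophile and 33% of its nucleophile, so the split factor gives a ratio of 2.02. Theta keeps 44% and 19%, so at its end the target step uses nucleophile more slowly than dimerisation, at a ratio of 0.555.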